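**Retrosynthetic overview**
- The depside ester bond between the ring A carboxyl carbon and O-4 of ring B is made late by mixed-anhydride acylation; all three benzyl groups are then removed in one final hydrogenolysis.
- Both halves come from one acid, 2,4-bis(benzyloxy)-6-pentylbenzoic acid 9. It is used as such for ring A, and converted by debenzylation, benzyl ester formation and 4-O-MOM / 2-O-methyl / de-MOM into the ring B phenol 14.
- Acid 9 is cut at C1–CO2H and C6–pentyl to 3,5-bis(benzyloxy)benzyne (from fluoroarene 3), pentylmagnesium bromide and CO2. The feature this rests on: in ring A and in ring B alike, the pentyl-bearing C6, the carboxyl-bearing C1 and the oxygen-bearing C2 are contiguous, with the second oxygen on C4, which is the pattern left by adding a carbon nucleophile and then CO2 across a 3,5-dialkoxyaryne.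
- No ring is constructed; both benzene rings are carried in intact from 5-fluororesorcinol.

Key step: step 2

Remark on the chemistry: the target has no stereocentre, and pentylmagnesium bromide is taken as the commercial ether solution (it can equally be made from 1-bromopentane and Mg turnings).

**Route**

Step 1
Reactants: 1 5-fluororesorcinol (5-fluorobenzene-1,3-diol); 2 benzyl bromide
Product: 3 1,3-bis(benzyloxy)-5-fluorobenzene
Conditions: BnBr (2.3 equiv), K2CO3 (3 equiv), DMF, 60 °C
Reagents that add atoms: benzyl bromide, BrCc1ccccc1
Why: Williamson ether synthesis on two unhindered phenols; the aryl fluoride is inert to carbonate.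

Step 2
Reactants: 3 1,3-bis(benzyloxy)-5-fluorobenzene; 4 pentylmagnesium bromide; 5 carbon dioxide
Product: 9 2,4-bis(benzyloxy)-6-pentylbenzoic acid, via aryllithium 6 (not isolated), via aryne 7 (not isolated), via arylmagnesium bromide 8 (not isolated)
Conditions: n-BuLi (0.95 equiv), THF, −78 °C, 1 h; then 4 (2.5 equiv, Et2O solution), −78 °C → rt; then dry CO2 gas, 0 °C → rt; then cold 1 M HCl work-up, acid isolated by base extraction
Reagents that add atoms: pentylmagnesium bromide, CCCCC[Mg]Br; carbon dioxide, O=C=O
Why: n-BuLi removes one of the two equivalent ring protons flanked by fluorine and a benzyloxy group to give aryllithium 6, which is stable at −78 °C and loses LiF on warming to give aryne 7 in the presence of the Grignard reagent. The pentyl group attacks the aryne carbon remote from the neighbouring benzyloxy group (the former C–F carbon), because the inductively withdrawing oxygen distorts the triple bond and stabilises the carbanion developing beside it, so magnesium sits ortho to oxygen in 8. Carbon dioxide carboxylates this aryl Grignard and acidic work-up should release acid 9 with the contiguous pentyl/carboxyl/oxygen triad. The closest known reaction type is the one-pot three-component coupling of 3-alkoxyarynes, generated from fluoroarenes, with Grignard reagents and CO2. No ring is closed and no stereocentre is formed; two skeletal C–C bonds are made. The selectivities needed are ring lithiation beside fluorine rather than between the two ethers or at a benzylic CH2 (secured by the acidifying fluorine and by n-BuLi at −78 °C, while the 2-lithio isomer cannot eliminate and ends as a separable fluoro acid), full consumption of the slight deficit of n-BuLi before any aryne forms (so that no butyl homologue arises), and distal addition to the aryne (secured by the ether on the carbon next to the triple bond).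

Step 3
Reactants: 9 2,4-bis(benzyloxy)-6-pentylbenzoic acid (about half of the material)
Product: 10 2,4-dihydroxy-6-pentylbenzoic acid (olivetolic acid)
Conditions: H2 (1 atm), 10% Pd/C, EtOAc, rt; concentrate below 30 °C
Reagents that add atoms: none
Why: Catalytic hydrogenolysis of the two benzyl aryl ethers, with nothing else reducible in 9; a cold work-up avoids decarboxylation of the β-resorcylic acid.

Step 4
Reactants: 10 2,4-dihydroxy-6-pentylbenzoic acid; 2 benzyl bromide
Product: 11 benzyl 2,4-dihydroxy-6-pentylbenzoate
Conditions: BnBr (1.05 equiv), KHCO3 (1.1 equiv), DMF, rt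
Reagents that add atoms: benzyl bromide, BrCc1ccccc1
Why: SN2 O-alkylation of the carboxylate; hydrogen carbonate ionises only the carboxylic acid, so the phenols should stay free.

Step 5
Reactants: 11 benzyl 2,4-dihydroxy-6-pentylbenzoate
Product: 12 benzyl 2-hydroxy-4-(methoxymethoxy)-6-pentylbenzoate
Conditions: MOMCl (1.1 equiv), iPr2NEt (1.5 equiv), CH2Cl2, 0 °C
Reagents that add atoms: chloromethyl methyl ether, COCCl
Why: Regioselective phenol alkylation (MOM ether formation): the 2-OH is hydrogen-bonded to the ester carbonyl and flanked by it, whereas the 4-OH is free, unhindered and more acidic.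

Step 6
Reactants: 12 benzyl 2-hydroxy-4-(methoxymethoxy)-6-pentylbenzoate
Product: 13 benzyl 2-methoxy-4-(methoxymethoxy)-6-pentylbenzoate
Conditions: MeI (3 equiv), K2CO3 (2 equiv), DMF, rt → 40 °C
Reagents that add atoms: iodomethane, CI
Why: Williamson methylation of the one remaining (chelated) phenol; the MOM ether and the benzyl ester are stable to carbonate.

Step 7
Reactants: 13 benzyl 2-methoxy-4-(methoxymethoxy)-6-pentylbenzoate
Product: 14 benzyl 4-hydroxy-2-methoxy-6-pentylbenzoate
Conditions: conc. HCl (cat.), MeOH, 45 °C
Reagents that add atoms: none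
Why: Acid-catalysed acetal exchange releases the phenol and sends the CH2 unit to dimethoxymethane; the di-ortho-substituted benzyl ester and the aryl methyl ether should not react.

Step 8
Reactants: 9 2,4-bis(benzyloxy)-6-pentylbenzoic acid; 14 benzyl 4-hydroxy-2-methoxy-6-pentylbenzoate
Product: 16 benzyl 4-{[2,4-bis(benzyloxy)-6-pentylbenzoyl]oxy}-2-methoxy-6-pentylbenzoate, via mixed anhydride 15 (not isolated)
Conditions: (CF3CO)2O (3 equiv), dry toluene, rt
Reagents that add atoms: none
Why: Mixed-anhydride esterification: the aroyl trifluoroacetate of this electron-rich, di-ortho-substituted acid reacts as an acylium-like donor and acylates the only free hydroxyl of 14, the classical way of joining depside halves.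

Step 9
Reactants: 16 benzyl 4-{[2,4-bis(benzyloxy)-6-pentylbenzoyl]oxy}-2-methoxy-6-pentylbenzoate
Product: 17 4-[(2,4-dihydroxy-6-pentylbenzoyl)oxy]-2-methoxy-6-pentylbenzoic acid (target)
Conditions: H2 (1 atm), 10% Pd/C, EtOAc, rt
Reagents that add atoms: none
Why: Hydrogenolysis of the two benzyl ethers and the benzyl ester; the aryl ester and the methyl ether are inert, and the aprotic solvent avoids transesterification of the depside link.

**Compound list**
1 | 5-fluororesorcinol (5-fluorobenzene-1,3-diol) | Oc1cc(O)cc(F)c1 | starting material
2 | benzyl bromide | BrCc1ccccc1 | starting material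
3 | 1,3-bis(benzyloxy)-5-fluorobenzene | Fc1cc(OCc2ccccc2)cc(OCc2ccccc2)c1 | intermediate
4 | pentylmagnesium bromide | CCCCC[Mg]Br | starting material
5 | carbon dioxide | O=C=O | starting material
6 | [2,4-bis(benzyloxy)-6-fluorophenyl]lithium | [Li]c1c(F)cc(OCc2ccccc2)cc1OCc1ccccc1 | intermediate
7 | 3,5-bis(benzyloxy)benzyne (3,5-bis(benzyloxy)-1,2-didehydrobenzene) | C1#CC(OCc2ccccc2)=CC(OCc2ccccc2)=C1 | intermediate
8 | [2,4-bis(benzyloxy)-6-pentylphenyl]magnesium bromide | CCCCCc1cc(OCc2ccccc2)cc(OCc2ccccc2)c1[Mg]Br | intermediate
9 | 2,4-bis(benzyloxy)-6-pentylbenzoic acid | CCCCCc1cc(OCc2ccccc2)cc(OCc2ccccc2)c1C(=O)O | intermediate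
10 | 2,4-dihydroxy-6-pentylbenzoic acid (olivetolic acid) | CCCCCc1cc(O)cc(O)c1C(=O)O | intermediate
11 | benzyl 2,4-dihydroxy-6-pentylbenzoate | CCCCCc1cc(O)cc(O)c1C(=O)OCc1ccccc1 | intermediate
12 | benzyl 2-hydroxy-4-(methoxymethoxy)-6-pentylbenzoate | CCCCCc1cc(OCOC)cc(O)c1C(=O)OCc1ccccc1 | intermediate
13 | benzyl 2-methoxy-4-(methoxymethoxy)-6-pentylbenzoate | CCCCCc1cc(OCOC)cc(OC)c1C(=O)OCc1ccccc1 | intermediate
14 | benzyl 4-hydroxy-2-methoxy-6-pentylbenzoate | CCCCCc1cc(O)cc(OC)c1C(=O)OCc1ccccc1 | intermediate
15 | 2,4-bis(benzyloxy)-6-pentylbenzoic trifluoroacetic anhydride | CCCCCc1cc(OCc2ccccc2)cc(OCc2ccccc2)c1C(=O)OC(=O)C(F)(F)F | intermediate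
16 | benzyl 4-{[2,4-bis(benzyloxy)-6-pentylbenzoyl]oxy}-2-methoxy-6-pentylbenzoate | CCCCCc1cc(OCc2ccccc2)cc(OCc2ccccc2)c1C(=O)Oc1cc(CCCCC)c(C(=O)OCc2ccccc2)c(OC)c1 | intermediate
17 | 4-[(2,4-dihydroxy-6-pentylbenzoyl)oxy]-2-methoxy-6-pentylbenzoic acid | CCCCCc1cc(O)cc(O)c1C(=O)Oc1cc(CCCCC)c(C(=O)O)c(OC)c1 | target

**Step count**
Total: 9 steps. Longest linear sequence: 9 steps (1 → 3 → 9 → 10 → 11 → 12 → 13 → 14 → 16 → 17); the ring A half joins from the common intermediate 9 at step 8.

**Steps most likely to fail**

1. Step 2 (aryne three-component coupling). What may go wrong: metalation at the wrong site (between the two ethers, or at a benzylic CH2 followed by Wittig rearrangement), butyl transfer from unconsumed n-BuLi to the aryne, or protonation of the hindered aryl Grignard before carboxylation. Fallback: the fallback sets out from benzyl bromide 2 together with commercial olivetol F1 and builds the same acid by classical arene functionalisation. Vilsmeier–Haack formylation of olivetol F1 (POCl3, DMF, 0 °C → rt, then aqueous hydrolysis) should give 2,4-dihydroxy-6-pentylbenzaldehyde F2. Bis-benzylation with 2 (K2CO3, DMF, 70 °C) should give 2,4-bis(benzyloxy)-6-pentylbenzaldehyde F3. Pinnick oxidation (NaClO2, NaH2PO4, 2-methyl-2-butene, t-BuOH/H2O) then returns to the route at acid 9.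

2. Step 8 (depside coupling). What may go wrong: slow acylation of a phenol deactivated by its para ester by a di-ortho-substituted acid, with competing trifluoroacetylation of the phenol or acid-induced loss of a benzyl ether. Fallback: the fallback sets out from acid 9 and replaces the acid-mediated mixed anhydride by a base-mediated acylation with an isolated acyl chloride. Acid 9 is converted with oxalyl chloride and catalytic DMF in CH2Cl2 into 2,4-bis(benzyloxy)-6-pentylbenzoyl chloride F4. Phenol 14 is deprotonated with NaH in THF at 0 °C and the sodium phenoxide is acylated by F4, returning to the route at 16.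

3. Step 5 (differentiation of the two phenols). What may go wrong: over-alkylation or alkylation at the chelated 2-OH, leaving the phenols undifferentiated. Fallback: the fallback sets out from diol ester 11 and acid 9 and changes the order of events so that no phenol protecting group is needed. Coupling of 11 with 9 under trifluoroacetic anhydride in toluene should take place at the non-chelated 4-OH and give benzyl 4-{[2,4-bis(benzyloxy)-6-pentylbenzoyl]oxy}-2-hydroxy-6-pentylbenzoate F5. Methylation of the remaining 2'-OH (MeI, K2CO3, acetone) then returns to the route at 16, bypassing steps 5 to 7.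

**Further compounds**
F1 | step 2 | olivetol (5-pentylbenzene-1,3-diol) | CCCCCc1cc(O)cc(O)c1
F2 | step 2 | 2,4-dihydroxy-6-pentylbenzaldehyde | CCCCCc1cc(O)cc(O)c1C=O
F3 | step 2 | 2,4-bis(benzyloxy)-6-pentylbenzaldehyde | CCCCCc1cc(OCc2ccccc2)cc(OCc2ccccc2)c1C=O
F4 | step 8 | 2,4-bis(benzyloxy)-6-pentylbenzoyl chloride | CCCCCc1cc(OCc2ccccc2)cc(OCc2ccccc2)c1C(Cl)=O
F5 | step 5 | benzyl 4-{[2,4-bis(benzyloxy)-6-pentylbenzoyl]oxy}-2-hydroxy-6-pentylbenzoate | CCCCCc1cc(OCc2ccccc2)cc(OCc2ccccc2)c1C(=O)Oc1cc(CCCCC)c(C(=O)OCc2ccccc2)c(O)c1
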